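**Strategy**

Numbering: C1 lactone carbonyl, C2, C3 (CH–O–O), C4 (CMe–O, ring fusion), C5 (ring CH2), C6 (CMe(chain)–O–O). In the 1,2-dioxane/γ-lactone bicycle the C5 methylene sits between C6, which can be a peroxycarbenium carbon, and C4, which can be a tertiary cation within reach of the C1 carboxyl. The route therefore cuts C5–C6 and C4–O together. One Lewis-acid step on an acyclic mixed methyl peroxyketal, built from an (R)-allylic hydroperoxide (isopropenyl group, tert-butyl ester arm) and an alkynyl methyl ketone ketal carrying the chain, should close both rings and set C4 and C6; saturating the alkyne then gives plakortolide K.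

Key step: step 8

Assumption: the peroxidase in step 6 is taken to consume the (3S)-hydroperoxide faster; the sense of the resolution has to be confirmed on this substrate before the material is used.

Remark: C3 is R in the hydroperoxide, the cyclisation precursor, the alkynyl lactone and the target; C6 has the same geometry in the alkynyl lactone and the target and only its CIP label changes (R with the alkynyl or alkenyl group, S with the saturated chain). The ketal carbon of the precursor is used as both epimers and is left undefined in its SMILES.

**Route**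

Step 1
Reactants: 1 bromobenzene; 2 1,10-dibromodecane
Product: 4 (10-bromodecyl)benzene, via phenylmagnesium bromide 3 (not isolated)
Conditions: Mg, THF, reflux; then added to 2 (3 equiv), Li2CuCl4 (cat.), THF, −10 to 0 °C
Reagents that add atoms: none
Why: Copper-catalysed cross-coupling of an aryl Grignard reagent with a primary alkyl bromide; the excess of dibromide should keep double arylation low and can be recovered by distillation.

Step 2
Reactants: 5 but-3-yn-2-one
Product: 6 3,3-dimethoxybut-1-yne
Conditions: HC(OMe)3, MeOH, TsOH (cat.), 0 °C to rt; K2CO3 quench, distillation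
Reagents that add atoms: trimethyl orthoformate, COC(OC)OC; methanol, CO
Why: Acid-catalysed ketalisation driven by the orthoformate as water scavenger, run cold and quenched with base so that conjugate addition of methanol to the ynone should stay minor.

Step 3
Reactants: 6 3,3-dimethoxybut-1-yne; 4 (10-bromodecyl)benzene
Product: 8 2,2-dimethoxy-14-phenyltetradec-3-yne, via lithium 3,3-dimethoxybut-1-yn-1-ide 7 (not isolated)
Conditions: n-BuLi, THF, −78 °C; then 4, DMPU, −78 °C to rt
Reagents that add atoms: none
Why: SN2 alkylation of a lithium acetylide by a primary bromide in THF/DMPU; the dimethyl ketal is inert to the base.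

Step 4
Reactants: 9 4-methylpent-3-enoic acid
Product: 10 tert-butyl 4-methylpent-3-enoate
Conditions: t-BuOC(=NH)CCl3 (2 equiv), CH2Cl2/cyclohexane, rt
Reagents that add atoms: tert-butyl 2,2,2-trichloroacetimidate, CC(C)(C)OC(=N)C(Cl)(Cl)Cl
Why: tert-Butyl transfer from the trichloroacetimidate to the carboxylic acid needs neither base nor strong acid, which should avoid both migration of the β,γ-alkene into conjugation and acid-induced lactonisation.

Step 5
Reactants: 10 tert-butyl 4-methylpent-3-enoate
Product: 11 tert-butyl 3-hydroperoxy-4-methylpent-4-enoate (racemic)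
Conditions: O2, hν (visible), tetraphenylporphyrin (cat.), CH2Cl2, 0 °C; chromatography, kept cold
Reagents that add atoms: dioxygen, O=O
Why: Schenck ene reaction of singlet oxygen: oxygen bonds to C3 and a hydrogen is taken from the geminal methyl group, which moves the alkene to C4=C5; C3 forms racemic, and the conjugated tertiary hydroperoxide from abstraction at C2 should be removable by chromatography.

Step 6
Reactants: 11 tert-butyl 3-hydroperoxy-4-methylpent-4-enoate (racemic)
Product: 12 tert-butyl (3R)-3-hydroperoxy-4-methylpent-4-enoate
Conditions: horseradish peroxidase, guaiacol, phosphate buffer pH 6, 20 °C, stopped slightly past half conversion; extraction, chromatography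
Reagents that add atoms: none
Why: Peroxidase-catalysed kinetic resolution of a secondary hydroperoxide: the enzyme reduces one enantiomer to the alcohol at the expense of guaiacol and the slow-reacting (3R)-hydroperoxide should be recovered, its configuration being checked by phosphine reduction of a sample to the alcohol.

Step 7
Reactants: 12 tert-butyl (3R)-3-hydroperoxy-4-methylpent-4-enoate; 8 2,2-dimethoxy-14-phenyltetradec-3-yne
Product: 13 tert-butyl (3R)-3-[(2-methoxy-14-phenyltetradec-3-yn-2-yl)peroxy]-4-methylpent-4-enoate (both ketal epimers)
Conditions: 8 (2 equiv), PPTS (10 mol%), 5 Å MS, CH2Cl2, 0 °C to rt; Et3N quench, chromatography on base-washed silica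
Reagents that add atoms: none
Why: Acid-catalysed transketalisation to a mixed peroxyketal: the ketal ionises to a methoxy-oxocarbenium ion that the hydroperoxide oxygen captures, excess ketal and methanol-binding sieves favour the mono-exchanged product, and C3 is not involved.

Step 8
Reactants: 13 tert-butyl (3R)-3-[(2-methoxy-14-phenyltetradec-3-yn-2-yl)peroxy]-4-methylpent-4-enoate (both ketal epimers)
Product: 16 (3R,4aR,7aR)-3,4a-dimethyl-3-(12-phenyldodec-1-yn-1-yl)tetrahydrofuro[3,2-c][1,2]dioxin-6(3H)-one, via alkynyl peroxycarbenium triflate 14 (not isolated), via O-tert-butyl lactonium triflate 15 (not isolated)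
Conditions: TMSOTf (1.2 equiv), 2,6-di-tert-butyl-4-methylpyridine (1.5 equiv), CH2Cl2 (0.01 M), −78 to −40 °C; NaHCO3 quench
Reagents that add atoms: none
Why: Proposed new method: TMSOTf silylates the ketal methoxy oxygen and expels MeOSiMe3, the resulting alkyne-conjugated peroxycarbenium ion 14 is attacked at C6 by the CH2 terminus of the C4=C5 isopropenyl group, and the tertiary C4 cation so formed is captured by the tert-butyl ester carbonyl oxygen to give lactonium ion 15, which loses isobutene to the hindered base. The closest known reaction types are Lewis-acid cyclisations of alkene- or allylsilane-bearing monoperoxyketals through peroxycarbenium ions and Prins-type cation–olefin cyclisations that end in capture by an ester or carboxyl group; their union on an alkynyl peroxyketal is untested. The 1,2-dioxane closes 6-endo-trig with Markovnikov polarity (C5–C6 bond; the 5-exo mode would need a primary cation) and the γ-lactone closes by 5-exo attack of the carbonyl oxygen on C4 (C4–O bond). C4 is controlled by the resolved C3 centre, because the short C2–C1 tether lets the carbonyl oxygen reach C4 only on the face cis to the C3 arm, which makes the lactone cis-fused; C6 is controlled by a chair transition state with the C3 arm equatorial, the slim alkynyl group (syn to the O–O bond in the ion) axial and methyl equatorial, and both ketal epimers converge because 14 is planar at C6. The step needs ionisation of C–OMe and not of C–OO (the silyl Lewis acid binds the more basic, less hindered ether oxygen), ester capture in preference to proton loss or halide capture (five-ring closure within the molecule, non-nucleophilic triflate, no chloride present) and facial selectivity at C6 (the steric difference between the rod-like alkynyl group and methyl).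

Step 9
Reactants: 16 (3R,4aR,7aR)-3,4a-dimethyl-3-(12-phenyldodec-1-yn-1-yl)tetrahydrofuro[3,2-c][1,2]dioxin-6(3H)-one
Product: 18 plakortolide K [(3S,4aR,7aR)-3,4a-dimethyl-3-(12-phenyldodecyl)tetrahydrofuro[3,2-c][1,2]dioxin-6(3H)-one], via Z-alkenyl peroxylactone 17 (not isolated)
Conditions: KO2CN=NCO2K (excess, in portions), AcOH, MeOH/CH2Cl2, 0 °C to rt
Reagents that add atoms: none
Why: Diimide reduction: hydrogen is delivered syn to the alkyne and then to the cis-alkene through a cyclic transition state, and the O–O bond, the lactone and the arene should be left alone; no stereocentre is touched.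

**Compound list**

1 | bromobenzene | Brc1ccccc1 | starting material
2 | 1,10-dibromodecane | BrCCCCCCCCCCBr | starting material
3 | phenylmagnesium bromide | Br[Mg]c1ccccc1 | intermediate (not isolated)
4 | (10-bromodecyl)benzene | BrCCCCCCCCCCc1ccccc1 | intermediate
5 | but-3-yn-2-one | CC(=O)C#C | starting material
6 | 3,3-dimethoxybut-1-yne | COC(C)(OC)C#C | intermediate
7 | lithium 3,3-dimethoxybut-1-yn-1-ide | [Li]C#CC(C)(OC)OC | intermediate (not isolated)
8 | 2,2-dimethoxy-14-phenyltetradec-3-yne | COC(C)(OC)C#CCCCCCCCCCCc1ccccc1 | intermediate
9 | 4-methylpent-3-enoic acid | CC(C)=CCC(=O)O | starting material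
10 | tert-butyl 4-methylpent-3-enoate | CC(C)=CCC(=O)OC(C)(C)C | intermediate
11 | tert-butyl 3-hydroperoxy-4-methylpent-4-enoate (racemic) | CC(=C)C(OO)CC(=O)OC(C)(C)C | intermediate
12 | tert-butyl (3R)-3-hydroperoxy-4-methylpent-4-enoate | CC(C)(C)OC(=O)C[C@@H](OO)C(C)=C | intermediate
13 | tert-butyl (3R)-3-[(2-methoxy-14-phenyltetradec-3-yn-2-yl)peroxy]-4-methylpent-4-enoate (both ketal epimers) | CC(C)(C)OC(=O)C[C@@H](OOC(C)(OC)C#CCCCCCCCCCCc1ccccc1)C(C)=C | intermediate
14 | alkynyl peroxycarbenium triflate (13 after loss of methoxide; C6=O(+)–O–C3) | CC(C)(C)OC(=O)C[C@@H](O[O+]=C(C)C#CCCCCCCCCCCc1ccccc1)C(C)=C.[O-]S(=O)(=O)C(F)(F)F | intermediate (not isolated)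
15 | O-tert-butyl lactonium triflate (cis-fused bicycle of 16 with C1 carrying O-tert-butyl and C1=O(+) to the oxygen on C4) | C[C@]1(C#CCCCCCCCCCCc2ccccc2)C[C@@]2(C)[O+]=C(OC(C)(C)C)C[C@H]2OO1.[O-]S(=O)(=O)C(F)(F)F | intermediate (not isolated)
16 | (3R,4aR,7aR)-3,4a-dimethyl-3-(12-phenyldodec-1-yn-1-yl)tetrahydrofuro[3,2-c][1,2]dioxin-6(3H)-one | C[C@]1(C#CCCCCCCCCCCc2ccccc2)C[C@@]2(C)OC(=O)C[C@H]2OO1 | intermediate
17 | (3R,4aR,7aR)-3,4a-dimethyl-3-[(1Z)-12-phenyldodec-1-en-1-yl]tetrahydrofuro[3,2-c][1,2]dioxin-6(3H)-one | C[C@]1(/C=C\CCCCCCCCCCc2ccccc2)C[C@@]2(C)OC(=O)C[C@H]2OO1 | intermediate (not isolated)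
18 | plakortolide K, (3S,4aR,7aR)-3,4a-dimethyl-3-(12-phenyldodecyl)tetrahydrofuro[3,2-c][1,2]dioxin-6(3H)-one | C[C@]1(CCCCCCCCCCCCc2ccccc2)C[C@@]2(C)OC(=O)C[C@H]2OO1 | target

**Step count and risks**

Total steps: 9. Longest linear sequence: 6 (steps 4 to 9, from 9).

Steps most likely to fail:

1. Step 8 (Proposed new method). The peroxyketal may ionise at the peroxide C–O bond and not at C–OMe. The C4 cation or the peroxycarbenium ion may lose a proton before the ester closes. Facial selectivity at C6 may be low, because the chair with the C3 arm axial competes. Fallback (known chemistry, sets out from 2 and returns at 18): the hydroperoxysilylation/oxa-Michael sequence known for this family of peroxylactones.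
   - 2 is coupled with benzylmagnesium chloride (Li2CuCl4) to give (11-bromoundecyl)benzene F1.
   - The Grignard reagent of F1 and 2,3-dibromopropene should give 2-bromo-14-phenyltetradec-1-ene F2.
   - The vinylmagnesium bromide from F2 opens (S)-2-methylglycidol (as its chloromagnesium alkoxide, CuI cat.) at the CH2 terminus to (2R)-2-methyl-4-methylidene-16-phenylhexadecane-1,2-diol F3.
   - Parikh–Doering oxidation should give (2R)-2-hydroxy-2-methyl-4-methylidene-16-phenylhexadecanal F4.
   - (Triphenylphosphoranylidene)ketene in hot toluene closes F4 to (5R)-5-methyl-5-(2-methylidene-14-phenyltetradecyl)furan-2(5H)-one F5.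
   - Mukaiyama–Isayama hydroperoxysilylation (Co(thd)2, O2, Et3SiH) of the electron-rich 1,1-disubstituted alkene should give (5R)-5-methyl-5-{2-methyl-14-phenyl-2-[(triethylsilyl)peroxy]tetradecyl}furan-2(5H)-one F6 as both C6 epimers.
   - Buffered fluoride releases (5R)-5-(2-hydroperoxy-2-methyl-14-phenyltetradecyl)-5-methylfuran-2(5H)-one F7.
   - Under Et2NH in CF3CH2OH, F7 adds to the butenolide from the face of its tether, which fixes C3 from C4. It should give 18 together with 6-epi-plakortolide K F8, to be separated by chromatography.

2. Step 6. The peroxidase may turn the substrate over slowly or discriminate its enantiomers poorly or in the opposite sense, since the carbinol carbon carries two medium-sized groups. Fallback (sets out from 11 and returns at 12): racemic 11 is separated into its enantiomers by preparative HPLC on a cellulose carbamate chiral phase (hexane/2-propanol, cold). The (3R) fraction is identified by reduction of a sample to the alcohol. This is independent of any enzyme preference and no new compound is made (F0).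

3. Step 7. Ionisation of the alkyne-deactivated ketal may be slow, so that acid-induced Hock-type cleavage of the allylic hydroperoxide or double exchange to a bis-peroxyketal competes. Fallback (sets out from 8 and returns at 13): 8 is converted with TMSOTf/i-Pr2NEt into 2-methoxy-14-phenyltetradec-1-en-3-yne F9. PPTS-catalysed Markovnikov addition of 12 across this enol ether should then give 13 irreversibly and without methanol to remove.

Further compounds
F1 | step 8 | (11-bromoundecyl)benzene | BrCCCCCCCCCCCc1ccccc1
F2 | step 8 | 2-bromo-14-phenyltetradec-1-ene | C=C(Br)CCCCCCCCCCCCc1ccccc1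
F3 | step 8 | (2R)-2-methyl-4-methylidene-16-phenylhexadecane-1,2-diol | C=C(CCCCCCCCCCCCc1ccccc1)C[C@@](CO)(C)O
F4 | step 8 | (2R)-2-hydroxy-2-methyl-4-methylidene-16-phenylhexadecanal | C=C(CCCCCCCCCCCCc1ccccc1)C[C@@](C=O)(C)O
F5 | step 8 | (5R)-5-methyl-5-(2-methylidene-14-phenyltetradecyl)furan-2(5H)-one | C=C(CCCCCCCCCCCCc1ccccc1)C[C@@]1(C)OC(=O)C=C1
F6 | step 8 | (5R)-5-methyl-5-{2-methyl-14-phenyl-2-[(triethylsilyl)peroxy]tetradecyl}furan-2(5H)-one (both epimers at the peroxide carbon) | CC[Si](CC)(CC)OOC(C)(CCCCCCCCCCCCc1ccccc1)C[C@@]1(C)OC(=O)C=C1
F7 | step 8 | (5R)-5-(2-hydroperoxy-2-methyl-14-phenyltetradecyl)-5-methylfuran-2(5H)-one (both epimers at the peroxide carbon) | OOC(C)(CCCCCCCCCCCCc1ccccc1)C[C@@]1(C)OC(=O)C=C1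
F8 | step 8 | 6-epi-plakortolide K, (3R,4aR,7aR)-3,4a-dimethyl-3-(12-phenyldodecyl)tetrahydrofuro[3,2-c][1,2]dioxin-6(3H)-one | C[C@@]1(CCCCCCCCCCCCc2ccccc2)C[C@@]2(C)OC(=O)C[C@H]2OO1
F0 | step 6 | none | none
F9 | step 7 | 2-methoxy-14-phenyltetradec-1-en-3-yne | C=C(OC)C#CCCCCCCCCCCc1ccccc1
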